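**Assumption:** the target has no sp³ stereocentres. Its only stereo-element is the (E)-enone (trans-CH=CH), so "single enantiomer" reduces to setting E geometry. The prenyl C=C is trisubstituted with two identical methyls and has no stereo-descriptor.

## Retrosynthetic overview
1. Disconnect the enone C=C (Claisen–Schmidt) to 3,4-dihydroxyacetophenone (10) and 4-hydroxy-2-methoxy-3-prenylbenzaldehyde (9).
2. Disconnect the aryl–prenyl bond of 9 by directed ortho-metalation at C3, which sits between the OMe and OMOM groups. The aldehyde is masked as a dioxolane so the aryllithium survives.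
3. This comes from commercial 4-hydroxy-2-methoxybenzaldehyde (1) after acetalisation and MOM protection.
4. No aromatic ring is built. The only ring made and removed is the temporary dioxolane, and the E-alkene is set last.

## Route

**Step 1**
Reactants: 1 (4-hydroxy-2-methoxybenzaldehyde); 2 (ethylene glycol)
Product: 3 (2-(4-hydroxy-2-methoxyphenyl)-1,3-dioxolane)
Conditions: TsOH·H2O (cat.), toluene, reflux, Dean–Stark
Reagents that add atoms: ethylene glycol, OCCO
Why: acid-catalysed acetalisation removes the electrophilic CHO so it is inert to the organolithium in Step 3. No stereocentre is formed.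

**Step 2**
Reactants: 3; 4 (chloromethyl methyl ether)
Product: 5 (2-[2-methoxy-4-(methoxymethoxy)phenyl]-1,3-dioxolane)
Conditions: NaH, DMF, 0 °C → rt; then MOMCl
Reagents that add atoms: MOMCl, ClCOC
Why: Williamson-type O-alkylation of the phenoxide gives a MOM ether that is base-stable and is a good directing group for lithiation. The acetal survives the basic conditions.

**Step 3**
Reactants: 5; 6 (prenyl bromide, 1-bromo-3-methylbut-2-ene)
Product: 7 (2-[2-methoxy-4-(methoxymethoxy)-3-(3-methylbut-2-en-1-yl)phenyl]-1,3-dioxolane)
Conditions: n-BuLi, THF, −78 → 0 °C; then CuBr·SMe2 (10 mol%), prenyl bromide, −78 °C → rt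
Reagents that add atoms: prenyl bromide, CC(C)=CCBr
Why: directed ortho-metalation occurs at C3, the only position flanked by two oxygen directing groups (OMe and OMOM). Cu(I)-catalysed SN2 alkylation of the aryllithium then installs the linear prenyl group. No stereocentre is formed.

**Step 4**
Reactants: 7; 8 (water)
Product: 9 (4-hydroxy-2-methoxy-3-prenylbenzaldehyde)
Conditions: 2 M HCl, THF/MeOH (1:1), 40 °C, 3 h
Reagents that add atoms: water, O
Why: one acidic hydrolysis removes both the dioxolane, which releases the CHO, and the aryl MOM ether, which releases the phenol. The prenyl alkene survives these mild conditions. No stereocentre is formed.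

**Step 5**
Reactants: 9; 10 (3,4-dihydroxyacetophenone)
Product: 11 (Licoagrochalcone C)
Conditions: KOH (aq., ~5 equiv), EtOH, rt → 50 °C, 24–48 h; then 2 M HCl to pH 2–3
Reagents that add atoms: none
Why: base-mediated Claisen–Schmidt (aldol/E1cB dehydration) with excess base to cover the three phenols. The thermodynamically controlled dehydration gives the conjugated (E)-chalcone, which sets the only stereo-element. The prenyl group and free catechol are retained, and the final acidification reprotonates the phenolates.

**Checks**
- The target SMILES gives a ketone ring with 3,4-(OH)2. The other ring carries CH=CH at C1, OMe at C2, prenyl at C3 and OH at C4. This matches 9 + 10 joined through C(=O)–CH=CH.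
- Atom balance:
  - Step 1: 1 + glycol − H2O gives 3.
  - Step 2: 3 + MOMCl − HCl gives 5.
  - Step 3: 5 + prenyl bromide − HBr gives 7.
  - Step 4: 7 + H2O gives 9 + ethylene glycol + CH2O + MeOH.
  - Step 5: 9 + 10 − H2O gives 11.
- The only stereo-element, the E-alkene, is formed in the last step and is not touched afterwards.

## Compound list
1 | 4-hydroxy-2-methoxybenzaldehyde | COc1cc(O)ccc1C=O | starting material
2 | ethylene glycol | OCCO | starting material
3 | 2-(4-hydroxy-2-methoxyphenyl)-1,3-dioxolane | COc1cc(O)ccc1C1OCCO1 | intermediate
4 | chloromethyl methyl ether (MOMCl) | ClCOC | starting material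
5 | 2-[2-methoxy-4-(methoxymethoxy)phenyl]-1,3-dioxolane | COc1cc(OCOC)ccc1C1OCCO1 | intermediate
6 | prenyl bromide (1-bromo-3-methylbut-2-ene) | CC(C)=CCBr | starting material
7 | 2-[2-methoxy-4-(methoxymethoxy)-3-(3-methylbut-2-enyl)phenyl]-1,3-dioxolane | COc1c(C2OCCO2)ccc(OCOC)c1CC=C(C)C | intermediate
8 | water | O | starting material (reagent)
9 | 4-hydroxy-2-methoxy-3-(3-methylbut-2-enyl)benzaldehyde | COc1c(C=O)ccc(O)c1CC=C(C)C | intermediate
10 | 3,4-dihydroxyacetophenone | CC(=O)c1ccc(O)c(O)c1 | starting material
11 | Licoagrochalcone C | COc1c(/C=C/C(=O)c2ccc(O)c(O)c2)ccc(O)c1CC=C(C)C | target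

**Total step count:** 5
**Longest linear sequence:** 5 steps (1 → 3 → 5 → 7 → 9 → 11)

## Three steps most likely to fail
1. **Step 3 (lithiation and prenylation).** Risks are competing lithiation ortho to the acetal, SN2′ reverse-prenyl product, and Wurtz coupling.
   Fallback: direct ortho-C-prenylation of phenol 1 (prenyl bromide, aq. KOH). Separate the C3 and C5 regioisomers, then carry on with Step 5 (a two-step route). This avoids organolithium chemistry altogether.
2. **Step 4 (global acid deprotection).** The ortho-prenylphenol product could cyclise to a 2,2-dimethylchromane, or the alkene could isomerise under acid.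
   Fallback: replace MOM with a SEM ether in Step 2. Hydrolyse the acetal under mild PPTS/acetone–H2O, then remove SEM with MgBr2 or TBAF, so no strong Brønsted acid is needed.
3. **Step 5 (Claisen–Schmidt on three free phenols).** The low electrophilicity of the phenolate aldehyde and catechol oxidation can give low yields.
   Fallback: switch to a protected version. Condense the MOM-protected aldehyde with 3,4-bis(MOM-oxy)acetophenone under NaOH/EtOH or acid-mediated conditions, then remove all MOM groups in one step. Alternatively, build the enone by Heck coupling of the corresponding aryl bromide with 3′,4′-protected vinyl ketone.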